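The plan rests on cutting C3–C4 and C3'–C4' of the two pyrrole rings, after exchanging the C3/C3' bromines for ester groups. The feature exploited is the four-carbon chain C3–C2–C2'–C3' that links ring A to ring B. It maps onto the CH2–CO–CO–CH2 core of diethyl ketipate, the ketone carbons becoming C2/C2' and the methylenes C3/C3'. The precursor is the twofold-symmetric bis(enamino ester) 6, each nitrogen bearing a CH2CH(OMe)2 arm (future C5 and C4). In one acid-mediated operation both acetals ionize, each enamine carbon captures its own cation, and two C–C bonds and both aromatic rings are formed. Ester removal and sixfold bromination then complete the target.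

Key step: step 3

Remark on the chemistry: ring A is N1/C2–C5 and ring B is N1'/C2'–C5'; 4 is drawn as the diketone although it should exist largely as its bis-enol; the target has no stereocentre, and its C2–C2' axis is treated as freely rotating, as in the given structure.

Step 1
Reactants: 1 diethyl oxalate; 2 ethyl acetate (2.5 equiv)
Product: 4 diethyl 3,4-dioxohexanedioate (diethyl ketipate), via disodium ketipate bis-enolate 3 (not isolated)
Conditions: NaOEt (2.2 equiv), Et2O, 0 °C to reflux; then cold 2 M HCl
Reagents that add atoms: none
Why: Twofold crossed Claisen condensation in which the non-enolizable, highly electrophilic oxalate acylates two ethyl acetate enolates, and formation of the sparingly soluble doubly deprotonated product 3 pulls both equilibria forward before acid releases 4.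

Step 2
Reactants: 4 diethyl 3,4-dioxohexanedioate; 5 aminoacetaldehyde dimethyl acetal (2.1 equiv)
Product: 6 diethyl (2Z,4Z)-3,4-bis[(2,2-dimethoxyethyl)amino]hexa-2,4-dienedioate
Conditions: cat. AcOH, 4 Å molecular sieves, toluene, rt to 40 °C
Reagents that add atoms: none
Why: Standard β-keto ester/primary amine condensation (enamino ester formation) at both electrophilic ketone carbons, in which the sieves remove water, the N–H···O=C hydrogen bond of each vinylogous carbamate sets the Z geometry, and the nearly neutral medium leaves both acetals intact.

Step 3
Reactants: 6 diethyl (2Z,4Z)-3,4-bis[(2,2-dimethoxyethyl)amino]hexa-2,4-dienedioate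
Product: 8 diethyl 1H,1'H-2,2'-bipyrrole-3,3'-dicarboxylate, via monocyclized pyrrolyl enamino ester 7 (not isolated)
Conditions: CF3CO2H/CH2Cl2 (1:1), slow addition of 6, 0.01 M, 0 °C to rt, N2
Reagents that add atoms: none
Why: CF3CO2H protonates a methoxy group of an acetal and expels methanol, the oxocarbenium carbon (future C4) is attacked by the β-carbon of the enamino ester on the same nitrogen (future C3), the cyclic iminium ion sheds its C3 proton, and loss of the second methanol through a nitrogen-stabilized allyl cation followed by loss of a C5 proton gives the aromatic ring of 7, after which the same sequence on the other half gives 8. The closest known reaction type is the acid cyclization of N-(2,2-dialkoxyethyl) β-enamino esters and enaminones to pyrrole-3-carboxylates and 3-acylpyrroles, a Knorr-type C–C closure that is run here twice in one molecule. Ring A and ring B each close 5-exo-trig at the oxocarbenium carbon with the enamine C=C inside the new ring, the enamine counterpart of a 5-(enolendo)-exo-trig closure, a mode that Baldwin's enolate rules rate as unfavourable but that this reaction class is known to pass because the cation is very reactive and aromatization removes the product from every equilibrium. No stereocentre is formed, and the Z geometry of 6 is irrelevant because reversible C-protonation lets each enamine rotate until its arm lies over C3. The step needs each cation to choose its own β-carbon over the β-carbon of the neighbouring enamine (a six-membered closure that would aromatize to a pyridine), over the neighbouring nitrogen or, in 7, the pyrrole N–H (six-membered N-closures), and over a second molecule. The shorter tether and the strong twist about the crowded C2–C2' bond, which holds the neighbouring enamine carbon out of reach of the arm, should favour the five-membered path, N-capture gives only N,O-acetals that re-ionize in the acid, and slow addition at high dilution together with the deactivating C3 esters should suppress intermolecular condensation and oligomerization of the α-free pyrroles.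

Step 4
Reactants: 8 diethyl 1H,1'H-2,2'-bipyrrole-3,3'-dicarboxylate
Product: 10 1H,1'H-2,2'-bipyrrole, via disodium bipyrrole-3,3'-dicarboxylate 9 (not isolated)
Conditions: NaOH (10 equiv), ethylene glycol, 190 °C, argon
Reagents that add atoms: none
Why: Ester saponification followed in the same pot by thermal protodecarboxylation, the classical way of stripping Knorr-type ester groups from pyrroles and bipyrroles, with ipso-protonation at C3/C3' assisted by the donor pyrrolyl group on the adjacent carbon.

Step 5
Reactants: 10 1H,1'H-2,2'-bipyrrole
Product: 11 3,3',4,4',5,5'-hexabromo-1H,1'H-2,2'-bipyrrole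
Conditions: NBS (6.3 equiv), THF, −78 °C to rt, dark, argon
Reagents that add atoms: N-bromosuccinimide, O=C1CCC(=O)N1Br
Why: Exhaustive electrophilic aromatic bromination of a very electron-rich heteroarene, which needs no regiocontrol because all six C–H positions are substituted, and in which each bromine makes the ring less prone to oxidation under the mild, acid-free conditions.

Compound list
1 | diethyl oxalate | CCOC(=O)C(=O)OCC | starting material
2 | ethyl acetate | CCOC(C)=O | starting material
3 | disodium (2Z,4Z)-1,6-diethoxy-1,6-dioxohexa-2,4-diene-3,4-diolate | [Na+].[Na+].CCOC(=O)/C=C([O-])/C([O-])=C/C(=O)OCC | intermediate (not isolated)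
4 | diethyl 3,4-dioxohexanedioate (diethyl ketipate) | CCOC(=O)CC(=O)C(=O)CC(=O)OCC | intermediate
5 | aminoacetaldehyde dimethyl acetal (2,2-dimethoxyethan-1-amine) | NCC(OC)OC | starting material
6 | diethyl (2Z,4Z)-3,4-bis[(2,2-dimethoxyethyl)amino]hexa-2,4-dienedioate | CCOC(=O)/C=C(NCC(OC)OC)/C(NCC(OC)OC)=C/C(=O)OCC | intermediate
7 | ethyl 2-[(1Z)-1-[(2,2-dimethoxyethyl)amino]-3-ethoxy-3-oxoprop-1-en-1-yl]-1H-pyrrole-3-carboxylate | CCOC(=O)/C=C(NCC(OC)OC)/c1[nH]ccc1C(=O)OCC | intermediate (not isolated)
8 | diethyl 1H,1'H-2,2'-bipyrrole-3,3'-dicarboxylate | CCOC(=O)c1cc[nH]c1-c1[nH]ccc1C(=O)OCC | intermediate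
9 | disodium 1H,1'H-2,2'-bipyrrole-3,3'-dicarboxylate | [Na+].[Na+].[O-]C(=O)c1cc[nH]c1-c1[nH]ccc1C([O-])=O | intermediate (not isolated)
10 | 1H,1'H-2,2'-bipyrrole | c1c[nH]c(c1)-c1ccc[nH]1 | intermediate
11 | 3,3',4,4',5,5'-hexabromo-1H,1'H-2,2'-bipyrrole | Brc1[nH]c(-c2[nH]c(Br)c(Br)c2Br)c(Br)c1Br | target

Total step count: 5. Longest linear sequence: 5 steps (from diethyl oxalate 1).

Steps most likely to fail

1. Step 3.
- What may go wrong: the tethered cation may be captured at the wrong site. It may close onto the β-carbon of the neighbouring enamine through a six-membered transition state, with aromatization to a six-membered ring. It may also close at nitrogen once the first ring exists, or the α-free pyrroles may oligomerize in the acid.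
- Fallback: it sets out from 4 and comes back at 8 by a twofold Hantzsch pyrrole synthesis. Compound 4 is treated with NH4OAc in EtOH to give diethyl (2Z,4Z)-3,4-diaminohexa-2,4-dienedioate F1. This is condensed with aqueous chloroacetaldehyde (2.2 equiv) in NaOAc-buffered EtOH at 0 to 60 °C.
- Why it differs: C3–C4 is now made first and intermolecularly, by attack of the enamine carbon on the aldehyde. Each ring then closes by a 5-exo-tet N-alkylation at C5, so no tethered cation has to choose between two enamine carbons. Installing nitrogen beforehand also avoids the competing furan formation.

2. Step 2.
- What may go wrong: the reaction may stall after the first condensation. The amine may cleave the 1,2-dione by retro-Claisen attack, or the first enamine nitrogen may lactamize onto the remote ester.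
- Fallback: it sets out from 4 and comes back at 6. Compound 4 is converted with HC(OEt)3 and cat. H2SO4 in EtOH into the bis(enol ether) diethyl (2E,4E)-3,4-diethoxyhexa-2,4-dienedioate F2. The geometry is drawn by analogy with 3-alkoxycrotonates and is of no consequence. Amine 5 (2.1 equiv, EtOH, rt to 50 °C) then replaces both ethoxy groups by conjugate addition–elimination.
- Why it differs: the amine never meets a free ketone, no water is formed, and the chelated Z,Z geometry of 6 is re-established.

3. Step 4.
- What may go wrong: protodecarboxylation of β-carboxylates that lack alkyl donors may be sluggish. The electron-rich product may also darken thermally or oxidatively at high temperature.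
- Fallback: it sets out from 8 and comes back at 11, bypassing 10. Saponification (KOH, aqueous EtOH, reflux, then HCl) gives 1H,1'H-2,2'-bipyrrole-3,3'-dicarboxylic acid F3. Excess Br2 with NaOAc in AcOH (rt to 50 °C) should brominate C4, C4', C5 and C5' and replace both carboxyl groups by ipso-bromodecarboxylation. This is the halodecarboxylation known for electron-rich heteroaromatic acids.
- Why it differs: the carboxyl groups temper the rings during the first brominations.

Further compounds
F1 | step 3 | diethyl (2Z,4Z)-3,4-diaminohexa-2,4-dienedioate | CCOC(=O)/C=C(N)/C(N)=C/C(=O)OCC
F2 | step 2 | diethyl (2E,4E)-3,4-diethoxyhexa-2,4-dienedioate | CCOC(=O)/C=C(OCC)\C(OCC)=C/C(=O)OCC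
F3 | step 4 | 1H,1'H-2,2'-bipyrrole-3,3'-dicarboxylic acid | OC(=O)c1cc[nH]c1-c1[nH]ccc1C(O)=O
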